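**Plan**

1. Feature: ring A of the flavone (C4a, C5, C6, C7, C8, C8a) carries oxygen on each of its four free carbons C5–C8. A squarate C4 unit holds exactly these four oxygenated carbons and only has to be fused onto the C4a–C8a edge of a finished γ-pyranone (ring C, already bearing ring B).
2. Retrosynthetic cuts, in order: the 4'-O–benzyl and 8-O–methyl bonds; the C8–C8a bond of ring A (back to a 4-hydroxy-4-pyranonyl-2,3-dimethoxycyclobutenone); the C5–C4a bond (pyranonylmagnesium plus dimethyl squarate); the C–I bond at the future C4a; the C2–C1' bond (cross-coupling); the 3-O–methyl and C2–Br bonds of pyromeconic acid.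
3. Forward: ring C is bought as pyromeconic acid, ring B is joined at C2 by Suzuki coupling, the squarate unit is attached at the pyranone carbon that becomes C4a, and ring A closes last by thermal 4π opening and 6π closure.
4. Stereochemistry: the target has no stereogenic element. The one stereocentre on the route (the carbinol carbon of the cyclobutenone) is racemic and is erased in the ring expansion.

Key step: step 6

Assumption: calycopterin is achiral, so "single enantiomer" is read as the one constitution given by the SMILES, and no asymmetric step is needed.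

Numbering remark: C2, C3, C4, C5 and C6 of pyranones 5 and 6 become C2, C3, C4, C4a and C8a of the flavone.

**Route**

Step 1
Reactants: 1 pyromeconic acid (3-hydroxy-4H-pyran-4-one)
Product: 2 2-bromo-3-hydroxy-4H-pyran-4-one
Conditions: NBS (1.0 equiv), MeCN, 0 °C to rt, dark
Reagents that add atoms: N-bromosuccinimide, O=C1CCC(=O)N1Br
Why: Electrophilic bromination of an enolic 3-hydroxy-4-pyranone should go to the carbon ortho to the hydroxyl (C2), the site at which kojic acid and allomaltol take up halogens, diazonium ions and Mannich electrophiles, and one equivalent of NBS at 0 °C should stop at the monobromide.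

Step 2
Reactants: 2 2-bromo-3-hydroxy-4H-pyran-4-one
Product: 3 2-bromo-3-methoxy-4H-pyran-4-one
Conditions: MeI, K2CO3, DMF, rt
Reagents that add atoms: iodomethane, CI
Why: Williamson O-methylation of the acidic enol with a mild carbonate base, as is routine for maltol and kojic acid; the enolate should be alkylated faster than the vinylogous acyl bromide is displaced.

Step 3
Reactants: 3 2-bromo-3-methoxy-4H-pyran-4-one; 4 4-(benzyloxy)phenylboronic acid
Product: 5 2-[4-(benzyloxy)phenyl]-3-methoxy-4H-pyran-4-one
Conditions: Pd(dppf)Cl2 (3 mol %), K2CO3, 1,4-dioxane/H2O 9:1, 80 °C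
Reagents that add atoms: none
Why: Suzuki–Miyaura coupling; the C2–Br bond is that of a β-bromo enone and undergoes oxidative addition easily, and the benzyl ether, methyl enol ether and pyranone should tolerate aqueous carbonate at 80 °C.

Step 4
Reactants: 5 2-[4-(benzyloxy)phenyl]-3-methoxy-4H-pyran-4-one
Product: 6 2-[4-(benzyloxy)phenyl]-5-iodo-3-methoxy-4H-pyran-4-one
Conditions: NIS (1.1 equiv), TFA (0.3 equiv), MeCN, rt to 40 °C, dark
Reagents that add atoms: N-iodosuccinimide, O=C1CCC(=O)N1I
Why: Electrophilic α-iodination of the γ-pyranone at C5, the only free carbon that is α to the carbonyl and β to the ring oxygen (as in the 3-halogenation of chromones and 4-pyranones); the benzyloxyphenyl ring is para-blocked and deactivated by conjugation with the pyranone carbonyl, so it should react more slowly.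

Step 5
Reactants: 6 2-[4-(benzyloxy)phenyl]-5-iodo-3-methoxy-4H-pyran-4-one; 7 dimethyl squarate (3,4-dimethoxycyclobut-3-ene-1,2-dione)
Product: 10 4-{6-[4-(benzyloxy)phenyl]-5-methoxy-4-oxo-4H-pyran-3-yl}-4-hydroxy-2,3-dimethoxycyclobut-2-en-1-one (racemic), via pyranonylmagnesium chloride 8 (not isolated), via chloromagnesium alkoxide 9 (not isolated)
Conditions: i-PrMgCl·LiCl (1.05 equiv), THF, −78 °C, 20 min; cannulate into 7 (1.3 equiv), THF, −78 °C; then H2O at −78 °C, neutral work-up
Reagents that add atoms: none
Why: Iodine–magnesium exchange with the turbo-Grignard reagent at −78 °C gives a carbonyl-chelated α-magnesiated β-alkoxy enone (the type known from 5-iodo-1,3-dioxin-4-ones and 5-iodouracils), which adds 1,2 to one of the two equivalent carbonyls of dimethyl squarate (standard organometal–squarate addition); the carbinol stereocentre forms as the racemate and is not needed later.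

Step 6
Reactants: 10 4-{6-[4-(benzyloxy)phenyl]-5-methoxy-4-oxo-4H-pyran-3-yl}-4-hydroxy-2,3-dimethoxycyclobut-2-en-1-one (racemic)
Product: 13 2-[4-(benzyloxy)phenyl]-5,8-dihydroxy-3,6,7-trimethoxy-4H-chromen-4-one, via dienylketene 11 (not isolated), via 8aH-chromene-4,8-dione 12 (not isolated)
Conditions: degassed dry p-xylene (0.02 M), 138 °C, Ar, 1–2 h; isolation under Ar
Reagents that add atoms: none
Why: Heating should cleave the bond between the carbonyl carbon and the carbinol carbon of the cyclobutenone in a conrotatory 4π ring opening to dienylketene 11; its ketene carbon then bonds to the pyranone CH carbon next to the ring oxygen (future C8a) in a thermal disrotatory 6π electrocyclisation that closes the six-membered carbocycle as dienone 12, and a hydrogen shift from C8a to the C8 oxygen aromatises ring A to hydroquinone 13. The closest known reaction is the Moore thermal ring expansion of squarate-derived 4-aryl-, 4-heteroaryl- and 4-alkenyl-4-hydroxycyclobutenones to annulated hydroquinones. The two squarate methoxy carbons become C6 and C7, the carbinol carbon becomes C5 and the ketene carbon becomes C8, so the only skeletal bond formed is C8–C8a. No lasting stereocentre arises: the sp3 centre at C8a of 12 is transient and racemic and disappears on tautomerisation, as does the carbinol centre of 10. The step needs torquoselectivity, which the donor hydroxyl supplies by rotating outward so that the pyranonyl group turns inward, cis to the ketene arm; it also needs site selectivity in the closure, which is secured because the other neighbour of the attachment carbon is the C4 carbonyl carbon and cannot take part. Exclusion of air should keep the electron-rich product at the hydroquinone level.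

Step 7
Reactants: 13 2-[4-(benzyloxy)phenyl]-5,8-dihydroxy-3,6,7-trimethoxy-4H-chromen-4-one
Product: 14 2-[4-(benzyloxy)phenyl]-5-hydroxy-3,6,7,8-tetramethoxy-4H-chromen-4-one
Conditions: Me2SO4 (1.05 equiv), K2CO3 (1.2 equiv), degassed acetone, rt to 40 °C, Ar
Reagents that add atoms: dimethyl sulfate, COS(=O)(=O)OC
Why: Williamson methylation with one equivalent of dimethyl sulfate should alkylate only the free 8-OH, because the 5-OH is held in a strong hydrogen bond to the peri C4 carbonyl and is not alkylated under these mild conditions (the classical partial methylation of 5-hydroxyflavones).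

Step 8
Reactants: 14 2-[4-(benzyloxy)phenyl]-5-hydroxy-3,6,7,8-tetramethoxy-4H-chromen-4-one
Product: 15 calycopterin, 5-hydroxy-2-(4-hydroxyphenyl)-3,6,7,8-tetramethoxy-4H-chromen-4-one
Conditions: H2 (1 atm), 10% Pd/C, EtOAc/MeOH, rt
Reagents that add atoms: none
Why: Catalytic hydrogenolysis of the benzyl aryl ether; the aryl methyl ethers, the chelated phenol and the tetrasubstituted C2=C3 bond of the flavone should be inert to Pd/C under 1 atm of hydrogen at room temperature.

**Compound list**

1 | pyromeconic acid (3-hydroxy-4H-pyran-4-one) | O=c1ccocc1O | starting material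
2 | 2-bromo-3-hydroxy-4H-pyran-4-one | O=c1ccoc(Br)c1O | intermediate
3 | 2-bromo-3-methoxy-4H-pyran-4-one | COc1c(Br)occc1=O | intermediate
4 | 4-(benzyloxy)phenylboronic acid | OB(O)c1ccc(OCc2ccccc2)cc1 | starting material
5 | 2-[4-(benzyloxy)phenyl]-3-methoxy-4H-pyran-4-one | COc1c(-c2ccc(OCc3ccccc3)cc2)occc1=O | intermediate
6 | 2-[4-(benzyloxy)phenyl]-5-iodo-3-methoxy-4H-pyran-4-one | COc1c(-c2ccc(OCc3ccccc3)cc2)occ(I)c1=O | intermediate
7 | dimethyl squarate (3,4-dimethoxycyclobut-3-ene-1,2-dione) | COC1=C(OC)C(=O)C1=O | starting material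
8 | {6-[4-(benzyloxy)phenyl]-5-methoxy-4-oxo-4H-pyran-3-yl}magnesium chloride (LiCl complex, not isolated) | COc1c(-c2ccc(OCc3ccccc3)cc2)occ([Mg]Cl)c1=O | intermediate
9 | chloromagnesium alkoxide of 10 (racemic, not isolated) | COC1=C(OC)C(O[Mg]Cl)(c2coc(-c3ccc(OCc4ccccc4)cc3)c(OC)c2=O)C1=O | intermediate
10 | 4-{6-[4-(benzyloxy)phenyl]-5-methoxy-4-oxo-4H-pyran-3-yl}-4-hydroxy-2,3-dimethoxycyclobut-2-en-1-one (racemic) | COC1=C(OC)C(O)(c2coc(-c3ccc(OCc4ccccc4)cc3)c(OC)c2=O)C1=O | intermediate
11 | (3Z)-4-{6-[4-(benzyloxy)phenyl]-5-methoxy-4-oxo-4H-pyran-3-yl}-4-hydroxy-2,3-dimethoxybuta-1,3-dien-1-one (dienylketene, not isolated) | O=C=C(OC)/C(OC)=C(/O)c1coc(-c2ccc(OCc3ccccc3)cc2)c(OC)c1=O | intermediate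
12 | 2-[4-(benzyloxy)phenyl]-5-hydroxy-3,6,7-trimethoxy-8aH-chromene-4,8-dione (racemic, not isolated) | O=C1C(OC)=C(OC)C(O)=C2C(=O)C(OC)=C(-c3ccc(OCc4ccccc4)cc3)OC12 | intermediate
13 | 2-[4-(benzyloxy)phenyl]-5,8-dihydroxy-3,6,7-trimethoxy-4H-chromen-4-one | COc1c(OC)c(O)c2c(=O)c(OC)c(-c3ccc(OCc4ccccc4)cc3)oc2c1O | intermediate
14 | 2-[4-(benzyloxy)phenyl]-5-hydroxy-3,6,7,8-tetramethoxy-4H-chromen-4-one | COc1c(OC)c(O)c2c(=O)c(OC)c(-c3ccc(OCc4ccccc4)cc3)oc2c1OC | intermediate
15 | calycopterin (5-hydroxy-2-(4-hydroxyphenyl)-3,6,7,8-tetramethoxy-4H-chromen-4-one; achiral) | COc1c(OC)c(O)c2c(=O)c(OC)c(-c3ccc(O)cc3)oc2c1OC | target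

**Totals and risks**

Total step count: 8. Longest linear sequence: 8 steps (1 to 15); 4 and 7 are purchased and enter in steps 3 and 5.

Steps most likely to fail:

1. Step 5. The magnesiated pyranone may fragment by β-elimination of the ring oxygen, which lies anti to the C–Mg bond, before it meets the squarate; the exchange reagent may also add to the pyranone or to the squarate. The fallback sets out from 6. Direct insertion of zinc dust (LiCl, THF, 25–40 °C) should give the more covalent and fragmentation-resistant {6-[4-(benzyloxy)phenyl]-5-methoxy-4-oxo-4H-pyran-3-yl}zinc iodide F1. MgCl2-promoted carbonyl addition of this organozinc to 7 should give the iodozinc alkoxide of 10 F2, and neutral aqueous work-up returns to the route at 10.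

2. Step 6. The ketene may be captured by the free tertiary hydroxyl (lactonisation to a butenolide) in competition with closure onto the pyranone carbon, and the unprotected hydroquinone may be lost to air oxidation during isolation. The fallback sets out from 10 and returns at 14.
   - Silylation (TBSOTf, 2,6-lutidine, CH2Cl2, −78 °C) should give 4-{6-[4-(benzyloxy)phenyl]-5-methoxy-4-oxo-4H-pyran-3-yl}-4-[(tert-butyldimethylsilyl)oxy]-2,3-dimethoxycyclobut-2-en-1-one F3.
   - Thermolysis under the conditions of step 6 should pass through the silyloxy dienylketene F4 and the 5-silyloxy-8aH-chromene-4,8-dione F5 to the mono-protected hydroquinone 2-[4-(benzyloxy)phenyl]-5-[(tert-butyldimethylsilyl)oxy]-8-hydroxy-3,6,7-trimethoxy-4H-chromen-4-one F6. This compound cannot lactonise and is far less prone to oxidation.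
   - Methylation of its only free phenol (MeI, K2CO3, acetone) should give 2-[4-(benzyloxy)phenyl]-5-[(tert-butyldimethylsilyl)oxy]-3,6,7,8-tetramethoxy-4H-chromen-4-one F7.
   - Desilylation (TBAF, AcOH, THF, 0 °C) returns to the route at 14.
   - This detour also removes the reliance of step 7 on chelation to tell the two hydroxyls apart.

3. Step 4. Iodination may occur on the benzyloxyphenyl ring ortho to the ether oxygen, or the pyranone may react too slowly. The fallback sets out from 5 and replaces electrophilic substitution by carbonyl-directed deprotonation. The TMP-zinc amide base containing MgCl2 (TMP2Zn·2MgCl2·2LiCl, 0.55 equiv, THF, −30 °C), which metalates chromones and γ-pyranones at the carbon α to the carbonyl, should give bis{6-[4-(benzyloxy)phenyl]-5-methoxy-4-oxo-4H-pyran-3-yl}zinc F8. Iodolysis (I2, THF, 0 °C) returns to the route at 6.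

Further compounds
F1 | step 5 | {6-[4-(benzyloxy)phenyl]-5-methoxy-4-oxo-4H-pyran-3-yl}zinc iodide | COc1c(-c2ccc(OCc3ccccc3)cc2)occ([Zn]I)c1=O
F2 | step 5 | iodozinc alkoxide of 10 (racemic) | COC1=C(OC)C(O[Zn]I)(c2coc(-c3ccc(OCc4ccccc4)cc3)c(OC)c2=O)C1=O
F3 | step 6 | 4-{6-[4-(benzyloxy)phenyl]-5-methoxy-4-oxo-4H-pyran-3-yl}-4-[(tert-butyldimethylsilyl)oxy]-2,3-dimethoxycyclobut-2-en-1-one (racemic) | COC1=C(OC)C(O[Si](C)(C)C(C)(C)C)(c2coc(-c3ccc(OCc4ccccc4)cc3)c(OC)c2=O)C1=O
F4 | step 6 | (3Z)-4-{6-[4-(benzyloxy)phenyl]-5-methoxy-4-oxo-4H-pyran-3-yl}-4-[(tert-butyldimethylsilyl)oxy]-2,3-dimethoxybuta-1,3-dien-1-one | O=C=C(OC)/C(OC)=C(/O[Si](C)(C)C(C)(C)C)c1coc(-c2ccc(OCc3ccccc3)cc2)c(OC)c1=O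
F5 | step 6 | 2-[4-(benzyloxy)phenyl]-5-[(tert-butyldimethylsilyl)oxy]-3,6,7-trimethoxy-8aH-chromene-4,8-dione (racemic) | O=C1C(OC)=C(OC)C(O[Si](C)(C)C(C)(C)C)=C2C(=O)C(OC)=C(-c3ccc(OCc4ccccc4)cc3)OC12
F6 | step 6 | 2-[4-(benzyloxy)phenyl]-5-[(tert-butyldimethylsilyl)oxy]-8-hydroxy-3,6,7-trimethoxy-4H-chromen-4-one | COc1c(OC)c(O[Si](C)(C)C(C)(C)C)c2c(=O)c(OC)c(-c3ccc(OCc4ccccc4)cc3)oc2c1O
F7 | step 6 | 2-[4-(benzyloxy)phenyl]-5-[(tert-butyldimethylsilyl)oxy]-3,6,7,8-tetramethoxy-4H-chromen-4-one | COc1c(OC)c(O[Si](C)(C)C(C)(C)C)c2c(=O)c(OC)c(-c3ccc(OCc4ccccc4)cc3)oc2c1OC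
F8 | step 4 | bis{6-[4-(benzyloxy)phenyl]-5-methoxy-4-oxo-4H-pyran-3-yl}zinc | COc1c(-c2ccc(OCc3ccccc3)cc2)occ([Zn]c2coc(-c3ccc(OCc4ccccc4)cc3)c(OC)c2=O)c1=O
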